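## The problem

Locants are those of the target decalin. Ring A is C1–C2–C3–C4–C4a–C8a (C1 carries the propanoic acid chain, C2 the isopropylidene group). Ring B is C4a–C5–C6–C7–C8–C8a (C5 carries CH3 and the arylmethyl group, C6 a CH3, C8a the angular CH3).

The target is a cis-fused decalin in which two quaternary carbons (C5 and C8a) flank the fusion CH (C4a), with the methine C6 next to C5 and the chain-bearing C1 next to C8a. The three methyl groups, the fusion hydrogen and the C1 chain lie on one face and the arylmethyl group on the other. Only C6 can be bought: it maps onto C3 of (R)-citronellal, with the aldehyde carbon as the benzylic carbon. C4a and C8a are tied together by the ring fusion, C5 has to be set with them, and C1 can be set last under the control of the finished bicycle. The awkward relationship is C6 to C8a: their methyl groups are cis-1,4 on ring B, so one of them must be axial in any chair through which ring B forms. The tetrasubstituted exocyclic alkene sits next to C1 with a carboxylic acid four atoms away, so strong acid would move the double bond or close a δ-lactone. The electron-rich 4-methoxyphenol is easily oxidized, so it stays masked until the last step and both carbonyl oxygens have to leave without allyl cations. The key step rests on two features. In ring A the angular C8a is 1,4 to C3, a CH2 that can be a carbonyl, so ring A can begin as a prochiral 4-methyl-4-alkylcyclohexa-2,5-dienone. The benzylic carbon can be a ketone, which makes C5 an enolate carbon placed for a 6-exo Michael addition that forms C5–C4a and closes ring B.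

## Retrosynthesis

**30 back to 27.** No skeletal bond is cut. The phenol comes from MOM ether 29, the acid from primary alcohol 28, and both ArCH2 and the free alcohol from aryl ketone benzyl ether 27 in one dissolving-metal operation. Oxidation to the acid is placed before phenol release so that the oxidant never meets a free 4-methoxyphenol. The forward steps must avoid strong acid because of the isopropylidene group.

**27 back to 23.** The C3 methylene is traced to the C3 ketone of 23 through dienyl triflate 25 and diene 26. Hydrazone reduction or deoxygenation of the allylic alcohol would pass through allyl intermediates and move the C2 double bond; triflate reduction and diimide do not. The forward sequence asks for α′-deprotonation of an α-alkylidene ketone and for a reduction that tells a disubstituted from a tetrasubstituted alkene.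

**23 back to 20.** The C1–chain bond and the C2=C(CH3)2 bond are cut. Conjugate addition to the remaining enone of 20 gives silyl enol ether 21, which fixes the enolate at C2; a ketal aldol (22) and loss of methanol give 23. This uses the second enone arm for exactly the two substituents ring A needs. It asks that the nucleophile enter C1 on the face of the angular methyl group.

**20 back to 18 (key cut).** The C5–C4a bond is cut. Bicycle 20, with three new stereocentres, falls back to the achiral dienone ring of 18 carrying a chain with one stereocentre. Cutting at C8a instead would leave a quaternary carbon to be made on a preformed ring. The forward Michael addition must choose one of two diastereotopic arms and the configuration of C5.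

**18 back to 13 and 14.** The dienone comes from cyclohexenone 17 by dehydrogenation, and 17 from α-methyl aldehyde 13 and methyl vinyl ketone 14 by enamine Michael addition and aldol condensation. This makes the quaternary C8a without any stereochemical demand.

**13 back to 8.** Aldehyde 13 is the one-carbon homologue of methyl ketone 11 (through enol ether 12). Ketone 11 comes from aldehyde 9 by methyl addition (10) and oxidation, and 9 from cleavage of the citronellal alkene in 8. Each step must leave the hindered aryl ketone alone.

**8 back to 1 and 3.** The α-methyl group is removed (6), the ketone is taken back to carbinol 5, and the aryl–carbon bond is cut to aryllithium 4 and (R)-citronellal 3. The lithium reagent comes from MOM ether 2 of phenol 1 by ortho-metalation.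

## Roads not taken

**Alternative 1:** The C5–C6 bond is cut. In the forward direction the silyl ketene acetal of a six-membered allylic lactone undergoes an Ireland–Claisen ring contraction to cyclohexene acid A1. The lactone ring fixes the ketene acetal geometry, and the concerted boat transition state sets C5 and C6 together with no diastereotopic arms and no equilibrium. In reliability of the ring-B stereochemistry this road is better than the chosen one. Its cost is that ring A, with C1, C4a, C8a and a stereodefined allylic carbinol at C8, must be built enantioselectively before ring B exists. Afterwards the neopentyl carboxyl group of A1 has to be turned into ArCH2, and the C7=C8 alkene must be saturated beside the isopropylidene group. Against this the chosen plan sets a ring A made by a simple annulation, a chiral-pool start and ring B with three stereocentres in one step. It accepts weaker control of the arm in return.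

**Alternative 2:** The C8a–C8 bond is cut. An anionic oxy-Cope rearrangement of a bicyclo[2.2.2]octenol alkoxide gives cis-decalenone A2. The rigid bicycle, made by a Diels–Alder reaction, locks the cis fusion and the C5/C4a/C8a relationship, and enolate formation makes the step irreversible. Here too the fusion and C5 are more secure than in the chosen plan. The weak points are these: the C6 methyl group must be added later to a ketone beside the quaternary C5, with its configuration left to a hydrogenation; the C1 chain and the isopropylidene group still have to be developed from the allylic silyl ether of A2; and absolute configuration needs an enantioselective cycloaddition. The chosen plan brings C6 from citronellal and is shorter.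

**Alternative 3:** The C4a–C4 bond is cut. A bromoacetal on the future benzylic arm gives a primary radical that closes 6-exo (Ueno–Stork cyclization) onto a cross-conjugated dienone that is ring B, giving acetal enone A3. The tether guarantees that C4 ends up cis to the benzylic arm, and the radical step tolerates most functionality. A3 is racemic unless a resolution or an auxiliary is added. C8a is still a CH to be alkylated, C6 still an alkene carbon, and the arene must later be added to a neopentyl aldehyde. It is longer than the chosen plan.

Key step: step 12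

Abbreviations: Ar′ = 5-methoxy-2-(methoxymethoxy)-3-methylphenyl; Bn = benzyl; names of bicyclic compounds use the target locants defined above.

Assumption: centres that are formed without control and erased later are carried as mixtures of epimers. These are the carbinol carbons of 5 and 10, the ketone α-carbon in 8–18, the aldehyde α-carbon of 13, the quaternary ring carbon of 17 and C2 of 22.

Step 1
Reactants: 1 4-methoxy-2-methylphenol
Product: 2 4-methoxy-1-(methoxymethoxy)-2-methylbenzene
Conditions: MOMCl, iPr2NEt, CH2Cl2, 0 °C to rt
Reagents that add atoms: chloromethyl methyl ether, COCCl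
Why: O-Alkylation of the phenol to an acetal (MOM protection); the ether survives every basic and organometallic step and directs the lithiation of step 2.

Step 2
Reactants: 2 4-methoxy-1-(methoxymethoxy)-2-methylbenzene; 3 (R)-citronellal
Product: 5 (3R)-1-Ar′-3,7-dimethyloct-6-en-1-ol (both carbinol epimers), via aryllithium 4 (not isolated)
Conditions: n-BuLi, TMEDA, THF, 0 °C; then 3, −78 °C; NH4Cl aq
Reagents that add atoms: none
Why: Directed ortho-metalation followed by 1,2-addition to the aldehyde; OCH2OCH3 is a stronger director than OCH3 and its only free ortho position is the one needed. The carbinol mixture is removed in step 3 and C3 of citronellal is not touched.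

Step 3
Reactants: 5 (3R)-1-Ar′-3,7-dimethyloct-6-en-1-ol
Product: 6 (3R)-1-Ar′-3,7-dimethyloct-6-en-1-one
Conditions: DMP, NaHCO3, CH2Cl2, rt
Reagents that add atoms: none
Why: Dess–Martin oxidation of the benzylic alcohol under buffered neutral conditions that spare the acetal and the alkene.

Step 4
Reactants: 6 (3R)-1-Ar′-3,7-dimethyloct-6-en-1-one
Product: 8 (3R)-1-Ar′-2,3,7-trimethyloct-6-en-1-one (C2 epimers), via lithium enolate 7 (not isolated)
Conditions: LiN(iPr)2, THF, −78 °C; MeI, −78 to 0 °C
Reagents that add atoms: iodomethane, CI
Why: Enolate C-methylation; the ketone can enolize only toward its CH2 group, and the tertiary α-CH of the product is too hindered for a second alkylation. The new centre is erased by the enolate of step 12.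

Step 5
Reactants: 8 (3R)-1-Ar′-2,3,7-trimethyloct-6-en-1-one
Product: 9 (4R)-6-Ar′-4,5-dimethyl-6-oxohexanal
Conditions: OsO4 (cat.), NaIO4, 2,6-lutidine, dioxane/H2O, rt
Reagents that add atoms: sodium periodate (oxygen source through OsO4), [Na+].[O-][I](=O)(=O)=O
Why: Lemieux–Johnson cleavage (osmylation, then periodate cleavage of the glycol) of the trisubstituted alkene; it is preferred to ozone, which would also attack the electron-rich arene.

Step 6
Reactants: 9 (4R)-6-Ar′-4,5-dimethyl-6-oxohexanal
Product: 10 (3R)-1-Ar′-6-hydroxy-2,3-dimethylheptan-1-one (carbinol epimers)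
Conditions: MeMgBr, THF, −78 °C; NH4Cl aq
Reagents that add atoms: methylmagnesium bromide, C[Mg]Br
Why: Grignard 1,2-addition; at −78 °C the aldehyde reacts and the α-branched, ortho-substituted aryl ketone does not. The carbinol mixture is oxidized in step 7.

Step 7
Reactants: 10 (3R)-1-Ar′-6-hydroxy-2,3-dimethylheptan-1-one
Product: 11 (3R)-1-Ar′-2,3-dimethylheptane-1,6-dione
Conditions: DMP, NaHCO3, CH2Cl2, rt
Reagents that add atoms: none
Why: Dess–Martin oxidation of the secondary alcohol to the methyl ketone.

Step 8
Reactants: 11 (3R)-1-Ar′-2,3-dimethylheptane-1,6-dione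
Product: 12 (3R)-1-Ar′-7-methoxy-2,3,6-trimethylhept-6-en-1-one (E and Z)
Conditions: MeOCH2PPh3Cl, KN(SiMe3)2, THF, 0 °C
Reagents that add atoms: (methoxymethyl)triphenylphosphonium chloride, COC[P+](c1ccccc1)(c1ccccc1)c1ccccc1.[Cl-]
Why: Wittig methoxymethylenation; the unhindered methyl ketone is the only carbonyl group open to the bulky ylide. Both alkene isomers give the same aldehyde.

Step 9
Reactants: 12 (3R)-1-Ar′-7-methoxy-2,3,6-trimethylhept-6-en-1-one
Product: 13 (5R)-7-Ar′-2,5,6-trimethyl-7-oxoheptanal (C2 epimers)
Conditions: 1 M HCl, THF, 0 °C to rt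
Reagents that add atoms: water, O
Why: Acid hydrolysis of the enol ether, which protonates on carbon much faster than the aryl MOM acetal is cleaved in cold dilute acid. The new α-centre becomes the prochiral quaternary carbon.

Step 10
Reactants: 13 (5R)-7-Ar′-2,5,6-trimethyl-7-oxoheptanal; 14 methyl vinyl ketone
Product: 17 4-[(3R)-5-Ar′-3,4-dimethyl-5-oxopentyl]-4-methylcyclohex-2-en-1-one, via enamine 15 (not isolated), via keto aldehyde 16 (not isolated)
Conditions: pyrrolidine, PhH, reflux (−H2O); 14, rt; AcOH, NaOAc, H2O, reflux
Reagents that add atoms: none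
Why: Stork enamine Michael addition followed by intramolecular aldol condensation (Robinson annulation of an α,α-disubstituted aldehyde) gives the 4,4-disubstituted cyclohex-2-enone. Only the aldehyde forms an enamine, and the buffered acid spares the MOM ether.

Step 11
Reactants: 17 4-[(3R)-5-Ar′-3,4-dimethyl-5-oxopentyl]-4-methylcyclohex-2-en-1-one
Product: 18 4-[(3R)-5-Ar′-3,4-dimethyl-5-oxopentyl]-4-methylcyclohexa-2,5-dien-1-one
Conditions: DDQ, dioxane, reflux
Reagents that add atoms: none
Why: Quinone dehydrogenation of a 4,4-disubstituted cyclohexenone (hydride abstraction from the enol, then proton loss), the usual entry to cross-conjugated dienones. The ring becomes achiral and its two enone arms diastereotopic.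

Step 12
Reactants: 18 4-[(3R)-5-Ar′-3,4-dimethyl-5-oxopentyl]-4-methylcyclohexa-2,5-dien-1-one
Product: 20 5-(Ar′-carbonyl)-5,6,8a-trimethyl-cis-decal-1-en-3-one (4a-H, 5-CH3, 6-CH3 and 8a-CH3 on one face, aroyl on the other), via potassium enolate 19 (not isolated)
Conditions: KOtBu (0.3 equiv), tBuOH/THF, rt to 40 °C; NH4Cl aq
Reagents that add atoms: none
Why: KOtBu reversibly removes the only acidic C–H of 18 to give the tetrasubstituted enolate 19, whose α-carbon (C5) adds to the β-carbon (C4a) of one enone arm; tBuOH protonates the ring-A enolate and leaves the second arm as the enone of 20. The closest known reaction type is the base-mediated desymmetrizing intramolecular Michael addition of tethered carbonyl nucleophiles to 4,4-disubstituted cyclohexa-2,5-dienones. Ring B closes 6-exo-trig. For C4a and C8a, the three-atom tether from C8a can reach C4a only on its own face, so the fusion is cis whatever else happens. For C5, axial attack puts the unreacted arm axial on the new chair, and the flat aroyl group rather than the methyl group is expected to take the axial site beside it, which is the wanted configuration (aroyl cis to C4); the reversibility of the addition lets this preference operate. Arm selection is what the step needs and what the substrate secures least: the wanted arm carries the C6 methyl group axial and anti to the aroyl group, the other arm carries it equatorial, so an irreversible closure would favour the wrong arm, whereas at equilibrium the two isomers should lie close in energy (two 1,3-diaxial CH3/H contacts against one gauche CH3/aroyl contact). The reaction is therefore run under equilibrating conditions, 20 is separated, and the other cis-fused isomers are returned to the same conditions.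

Step 13
Reactants: 20 5-(Ar′-carbonyl)-5,6,8a-trimethyl-cis-decal-1-en-3-one
Product: 21 1-[3-(benzyloxy)propyl]-5-(Ar′-carbonyl)-5,6,8a-trimethyl-3-(trimethylsilyloxy)-cis-decal-2-ene (C1 chain on the face of the methyl groups)
Conditions: BnO(CH2)3MgBr, CuBr·SMe2 (cat.), Me3SiCl, HMPA, THF, −78 °C; Et3N
Reagents that add atoms: [3-(benzyloxy)propyl]magnesium bromide, Br[Mg]CCCOCc1ccccc1; chlorotrimethylsilane, C[Si](C)(C)Cl
Why: Copper-catalysed, silyl chloride-accelerated conjugate addition of a Grignard reagent; the axial aroyl group and ring B cover one face of the enone, so the chain should enter C1 on the face of the angular methyl group, as the target requires. Trapping as the silyl enol ether keeps the regiodefined C2 enolate from adding to the nearby aryl ketone.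

Step 14
Reactants: 21 1-[3-(benzyloxy)propyl]-5-(Ar′-carbonyl)-5,6,8a-trimethyl-3-(trimethylsilyloxy)-cis-decal-2-ene
Product: 22 1-[3-(benzyloxy)propyl]-2-(2-methoxypropan-2-yl)-5-(Ar′-carbonyl)-5,6,8a-trimethyl-cis-decalin-3-one (C2 epimers)
Conditions: Me2C(OMe)2, Me3SiOTf (cat.), CH2Cl2, −78 °C
Reagents that add atoms: 2,2-dimethoxypropane, COC(C)(C)OC
Why: Mukaiyama-type aldol addition of the silyl enol ether to the oxocarbenium ion of a ketal places the three-carbon unit regiospecifically at C2. The acetone ketal ionizes far more readily than the formaldehyde-derived MOM acetal at −78 °C.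

Step 15
Reactants: 22 1-[3-(benzyloxy)propyl]-2-(2-methoxypropan-2-yl)-5-(Ar′-carbonyl)-5,6,8a-trimethyl-cis-decalin-3-one
Product: 23 1-[3-(benzyloxy)propyl]-2-(propan-2-ylidene)-5-(Ar′-carbonyl)-5,6,8a-trimethyl-cis-decalin-3-one
Conditions: DBU, PhMe, 80 °C
Reagents that add atoms: none
Why: E1cB loss of methanol from the β-methoxy ketone gives the conjugated exocyclic enone, the only alkene position reachable from the C2 enolate.

Step 16
Reactants: 23 1-[3-(benzyloxy)propyl]-2-(propan-2-ylidene)-5-(Ar′-carbonyl)-5,6,8a-trimethyl-cis-decalin-3-one
Product: 25 1-[3-(benzyloxy)propyl]-2-(propan-2-ylidene)-5-(Ar′-carbonyl)-5,6,8a-trimethyl-cis-decal-3-en-3-yl trifluoromethanesulfonate, via potassium dienolate 24 (not isolated)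
Conditions: KN(SiMe3)2, THF, −78 °C; PhNTf2
Reagents that add atoms: N-phenylbis(trifluoromethanesulfonimide), O=S(=O)(N(c1ccccc1)S(=O)(=O)C(F)(F)F)C(F)(F)F
Why: Kinetic deprotonation of an α-alkylidene ketone takes place at the α′-CH2 (C4), and O-sulfonylation of the cross-conjugated dienolate gives the dienyl triflate; the aryl ketone has no α-hydrogen. Low temperature and immediate trapping keep this enolate from opening ring B by retro-Michael reaction.

Step 17
Reactants: 25 dienyl triflate
Product: 26 1-[3-(benzyloxy)propyl]-2-(propan-2-ylidene)-5-(Ar′-carbonyl)-5,6,8a-trimethyl-cis-decal-3-ene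
Conditions: Pd(OAc)2 (cat.), PPh3, HCO2H, Bu3N, DMF, 60 °C
Reagents that add atoms: none
Why: Palladium-catalysed formate reduction of an enol triflate (oxidative addition, decarboxylation of formate to the hydride, reductive elimination) replaces C–O by C–H with both double bonds held in place. The C3 oxygen thus leaves without any allyl cation, anion or radical that could move the isopropylidene double bond.

Step 18
Reactants: 26 diene
Product: 27 1-[3-(benzyloxy)propyl]-2-(propan-2-ylidene)-5-(Ar′-carbonyl)-5,6,8a-trimethyl-cis-decalin
Conditions: TsNHNH2, NaOAc, DME/H2O, reflux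
Reagents that add atoms: none
Why: Diimide reduction transfers H2 in a concerted syn fashion to the cis-disubstituted ring alkene; the tetrasubstituted alkene, the aryl ketone and the benzyl ether are inert to it.

Step 19
Reactants: 27 aryl ketone benzyl ether
Product: 28 3-[5-(Ar′-methyl)-5,6,8a-trimethyl-2-(propan-2-ylidene)-cis-decalin-1-yl]propan-1-ol
Conditions: Li, NH3/THF, −78 to −33 °C; NH4Cl
Reagents that add atoms: none
Why: Dissolving-metal reduction takes the aryl ketone through its ketyl to the benzylic alkoxide, and the ammonium chloride quench in the presence of excess lithium hydrogenolyses the benzylic C–O bond to ArCH2; the benzyl ether is cleaved to the alcohol in the same operation. Without an alcohol as proton source the isolated tetrasubstituted alkene and the alkoxy-substituted arene are not reduced.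

Step 20
Reactants: 28 primary alcohol
Product: 29 3-[5-(Ar′-methyl)-5,6,8a-trimethyl-2-(propan-2-ylidene)-cis-decalin-1-yl]propanoic acid
Conditions: TEMPO (cat.), PhI(OAc)2, MeCN/H2O, rt
Reagents that add atoms: water, O
Why: Oxoammonium-mediated oxidation of the primary alcohol through the aldehyde hydrate to the acid under near-neutral conditions that spare the alkene and the acetal. The phenol is still protected, so no quinone can form.

Step 21
Reactants: 29 MOM-protected acid
Product: 30 3-{5-[(2-hydroxy-5-methoxy-3-methylphenyl)methyl]-5,6,8a-trimethyl-2-(propan-2-ylidene)-cis-decalin-1-yl}propanoic acid (target)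
Conditions: PPTS, tBuOH, 80 °C
Reagents that add atoms: none
Why: Mild acid-catalysed transacetalization removes the aryl MOM group. The weak acid does not protonate the tetrasubstituted alkene, so neither double-bond migration nor lactonization onto C2 is expected.

## Compound list

1 | 4-methoxy-2-methylphenol | Cc1cc(OC)ccc1O | starting material
2 | 4-methoxy-1-(methoxymethoxy)-2-methylbenzene | COCOc1ccc(OC)cc1C | intermediate
3 | (R)-citronellal | C[C@H](CCC=C(C)C)CC=O | starting material
4 | [5-methoxy-2-(methoxymethoxy)-3-methylphenyl]lithium | [Li]c1cc(OC)cc(C)c1OCOC | intermediate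
5 | (3R)-1-Ar′-3,7-dimethyloct-6-en-1-ol, carbinol epimers | C[C@H](CCC=C(C)C)CC(O)c1cc(OC)cc(C)c1OCOC | intermediate
6 | (3R)-1-Ar′-3,7-dimethyloct-6-en-1-one | C[C@H](CCC=C(C)C)CC(=O)c1cc(OC)cc(C)c1OCOC | intermediate
7 | lithium enolate of 6 | [Li+].C[C@H](CCC=C(C)C)C=C([O-])c1cc(OC)cc(C)c1OCOC | intermediate
8 | (3R)-1-Ar′-2,3,7-trimethyloct-6-en-1-one, C2 epimers | C[C@H](CCC=C(C)C)C(C)C(=O)c1cc(OC)cc(C)c1OCOC | intermediate
9 | (4R)-6-Ar′-4,5-dimethyl-6-oxohexanal | C[C@H](CCC=O)C(C)C(=O)c1cc(OC)cc(C)c1OCOC | intermediate
10 | (3R)-1-Ar′-6-hydroxy-2,3-dimethylheptan-1-one | C[C@H](CCC(C)O)C(C)C(=O)c1cc(OC)cc(C)c1OCOC | intermediate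
11 | (3R)-1-Ar′-2,3-dimethylheptane-1,6-dione | C[C@H](CCC(C)=O)C(C)C(=O)c1cc(OC)cc(C)c1OCOC | intermediate
12 | (3R)-1-Ar′-7-methoxy-2,3,6-trimethylhept-6-en-1-one, E and Z | C[C@H](CCC(C)=COC)C(C)C(=O)c1cc(OC)cc(C)c1OCOC | intermediate
13 | (5R)-7-Ar′-2,5,6-trimethyl-7-oxoheptanal | C[C@H](CCC(C)C=O)C(C)C(=O)c1cc(OC)cc(C)c1OCOC | intermediate
14 | methyl vinyl ketone | CC(=O)C=C | starting material
15 | pyrrolidine enamine of 13 | C[C@H](CCC(C)=CN2CCCC2)C(C)C(=O)c1cc(OC)cc(C)c1OCOC | intermediate
16 | (5R)-7-Ar′-2,5,6-trimethyl-7-oxo-2-(3-oxobutyl)heptanal | C[C@H](CCC(C)(C=O)CCC(C)=O)C(C)C(=O)c1cc(OC)cc(C)c1OCOC | intermediate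
17 | 4-[(3R)-5-Ar′-3,4-dimethyl-5-oxopentyl]-4-methylcyclohex-2-en-1-one | C[C@H](CCC1(C)C=CC(=O)CC1)C(C)C(=O)c2cc(OC)cc(C)c2OCOC | intermediate
18 | 4-[(3R)-5-Ar′-3,4-dimethyl-5-oxopentyl]-4-methylcyclohexa-2,5-dien-1-one, both epimers at the ketone α-carbon | C[C@H](CCC1(C)C=CC(=O)C=C1)C(C)C(=O)c2cc(OC)cc(C)c2OCOC | intermediate
19 | potassium enolate of 18 | [K+].C[C@H](CCC1(C)C=CC(=O)C=C1)C(C)=C([O-])c2cc(OC)cc(C)c2OCOC | intermediate
20 | 5-(Ar′-carbonyl)-5,6,8a-trimethyl-cis-decal-1-en-3-one; 4a-H, 5-CH3, 6-CH3, 8a-CH3 on one face, aroyl on the other | COc1cc(C)c(OCOC)c(C(=O)[C@]2(C)[C@@H]3CC(=O)C=C[C@]3(C)CC[C@H]2C)c1 | intermediate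
21 | silyl enol ether: 1-[3-(benzyloxy)propyl]-3-(trimethylsilyloxy)-cis-decal-2-ene, chain cis to 8a-CH3 | COc1cc(C)c(OCOC)c(C(=O)[C@]2(C)[C@@H]3CC(O[Si](C)(C)C)=C[C@@H](CCCOCc4ccccc4)[C@]3(C)CC[C@H]2C)c1 | intermediate
22 | β-methoxy ketone: 2-(2-methoxypropan-2-yl)-cis-decalin-3-one, C2 epimers | COc1cc(C)c(OCOC)c(C(=O)[C@]2(C)[C@@H]3CC(=O)C(C(C)(C)OC)[C@@H](CCCOCc4ccccc4)[C@]3(C)CC[C@H]2C)c1 | intermediate
23 | 2-(propan-2-ylidene)-cis-decalin-3-one with C1 chain and C5 aroyl | COc1cc(C)c(OCOC)c(C(=O)[C@]2(C)[C@@H]3CC(=O)C(=C(C)C)[C@@H](CCCOCc4ccccc4)[C@]3(C)CC[C@H]2C)c1 | intermediate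
24 | potassium 3-en-3-olate (cross-conjugated dienolate) of 23 | [K+].COc1cc(C)c(OCOC)c(C(=O)[C@]2(C)[C@@H]3C=C([O-])C(=C(C)C)[C@@H](CCCOCc4ccccc4)[C@]3(C)CC[C@H]2C)c1 | intermediate
25 | dienyl triflate (C3 triflate, C3=C4 and C2 isopropylidene) | COc1cc(C)c(OCOC)c(C(=O)[C@]2(C)[C@@H]3C=C(OS(=O)(=O)C(F)(F)F)C(=C(C)C)[C@@H](CCCOCc4ccccc4)[C@]3(C)CC[C@H]2C)c1 | intermediate
26 | diene (C3=C4 and C2 isopropylidene) | COc1cc(C)c(OCOC)c(C(=O)[C@]2(C)[C@@H]3C=CC(=C(C)C)[C@@H](CCCOCc4ccccc4)[C@]3(C)CC[C@H]2C)c1 | intermediate
27 | aryl ketone benzyl ether with C3 and C4 saturated | COc1cc(C)c(OCOC)c(C(=O)[C@]2(C)[C@@H]3CCC(=C(C)C)[C@@H](CCCOCc4ccccc4)[C@]3(C)CC[C@H]2C)c1 | intermediate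
28 | 3-[5-(Ar′-methyl)-5,6,8a-trimethyl-2-(propan-2-ylidene)-cis-decalin-1-yl]propan-1-ol | COc1cc(C)c(OCOC)c(C[C@]2(C)[C@@H]3CCC(=C(C)C)[C@@H](CCCO)[C@]3(C)CC[C@H]2C)c1 | intermediate
29 | 3-[5-(Ar′-methyl)-5,6,8a-trimethyl-2-(propan-2-ylidene)-cis-decalin-1-yl]propanoic acid | COc1cc(C)c(OCOC)c(C[C@]2(C)[C@@H]3CCC(=C(C)C)[C@@H](CCC(=O)O)[C@]3(C)CC[C@H]2C)c1 | intermediate
30 | CNP0299684.4 | COc1cc(C)c(O)c(C[C@]2(C)[C@@H]3CCC(=C(C)C)[C@@H](CCC(=O)O)[C@]3(C)CC[C@H]2C)c1 | target

## Step count and least certain steps

Total: 21 steps. Longest linear sequence: 21 steps, from 1; citronellal 3 and methyl vinyl ketone 14 enter along it.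

**Step 12 (key step).** The most likely failure is closure onto the wrong enone arm, with the wrong C5 epimer as a lesser risk. The chair imposed by axial attack keeps the C6 methyl group equatorial only for the unwanted arm, so the wanted isomer depends on an equilibrium between isomers of similar energy and on recycling. The fallback lets a catalyst choose the arm before ring B exists. Dienone 18 is treated with [BnO(CH2)3]2Zn, Cu(OTf)2 (cat.) and a binaphthol-derived phosphoramidite ligand (PhMe, −30 °C), a known enantioselective conjugate addition to 4,4-disubstituted cyclohexadienones, and the zinc enolate is silylated (Me3SiOTf, Et3N) to give silyl dienol ether F1. The alkyl group enters C1 anti to the larger substituent of C8a, and the ligand enantiomer selects the arm. Ketal aldol as in step 14 gives β-methoxy ketone F2, and DBU gives isopropylidene dienone F3. KOtBu/tBuOH then closes ring B onto the only enone arm left, so only C5 remains to be settled by equilibration. The sequence rejoins the route at 23.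

**Step 16.** Deprotonation may occur at a γ-methyl group of the isopropylidene unit instead of the hindered α′-CH2, or ring B may open by retro-Michael reaction from the C4 enolate before it is sulfonylated. Fallback from 23: LiAlH4 (THF, 0 °C) reduces both ketones to diol F5, and Ac2O/DMAP/pyridine gives diacetate F6. Li/NH3 (then NH4Cl) cleaves the benzylic and the allylic C–O bonds and the benzyl ether in one operation; the allyl anion is expected to protonate at its secondary terminus C3 and so keep the tetrasubstituted alkene. This returns to the route at 28.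

**Step 19.** Hydrogenolysis may stop at the benzylic alcohol because the hindered alkoxide loses oxygen slowly, or the electron-rich ring may be partly reduced if the quench is slow. Fallback from 27: LiAlH4 gives benzylic alcohol F7, and NaH, CS2, MeI give xanthate F8. Bu3SnH/AIBN in PhMe at reflux (Barton–McCombie deoxygenation) gives deoxygenated benzyl ether F9. A short Li/NH3 treatment then only has to cleave the benzyl ether and gives 28.

**Step 11.** The quinone may oxidize the benzylic methyl group of the electron-rich arene, or the acidic hydroquinone formed at reflux may remove the MOM group. Fallback from 17: LiN(iPr)2 then Me3SiCl (THF, −78 °C) deprotonates the accessible α′-CH2 of the enone rather than the hindered α-CH of the aryl ketone and gives silyl dienol ether F4. Pd(OAc)2 in MeCN (Saegusa–Ito oxidation) gives 18.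

## Further compounds

F1 | step 12 | silyl dienol ether from conjugate addition to 18 | C[Si](C)(C)OC1=C[C@@H](CCCOCc2ccccc2)[C@](C)(CC[C@@H](C)C(C)C(=O)c3cc(OC)cc(C)c3OCOC)C=C1
F2 | step 12 | monocyclic β-methoxy ketone enone | O=C1C=C[C@@](C)(CC[C@@H](C)C(C)C(=O)c2cc(OC)cc(C)c2OCOC)[C@H](CCCOCc3ccccc3)C1C(C)(C)OC
F3 | step 12 | monocyclic isopropylidene dienone | O=C1C=C[C@@](C)(CC[C@@H](C)C(C)C(=O)c2cc(OC)cc(C)c2OCOC)[C@H](CCCOCc3ccccc3)C1=C(C)C
F4 | step 11 | silyl dienol ether of 17 | C[C@H](CCC1(C)C=CC(O[Si](C)(C)C)=CC1)C(C)C(=O)c2cc(OC)cc(C)c2OCOC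
F5 | step 16 | diol from reduction of both ketones of 23 | COc1cc(C)c(OCOC)c(C(O)[C@]2(C)[C@@H]3CC(O)C(=C(C)C)[C@@H](CCCOCc4ccccc4)[C@]3(C)CC[C@H]2C)c1
F6 | step 16 | diacetate of F5 | COc1cc(C)c(OCOC)c(C(OC(C)=O)[C@]2(C)[C@@H]3CC(OC(C)=O)C(=C(C)C)[C@@H](CCCOCc4ccccc4)[C@]3(C)CC[C@H]2C)c1
F7 | step 19 | benzylic alcohol from 27 | COc1cc(C)c(OCOC)c(C(O)[C@]2(C)[C@@H]3CCC(=C(C)C)[C@@H](CCCOCc4ccccc4)[C@]3(C)CC[C@H]2C)c1
F8 | step 19 | S-methyl xanthate of F7 | COc1cc(C)c(OCOC)c(C(OC(=S)SC)[C@]2(C)[C@@H]3CCC(=C(C)C)[C@@H](CCCOCc4ccccc4)[C@]3(C)CC[C@H]2C)c1
F9 | step 19 | deoxygenated benzyl ether | COc1cc(C)c(OCOC)c(C[C@]2(C)[C@@H]3CCC(=C(C)C)[C@@H](CCCOCc4ccccc4)[C@]3(C)CC[C@H]2C)c1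
A1 | alternative 1 | ring-B cyclohexene carboxylic acid | OC(=O)[C@]2(C)[C@@H]3CCC(=C(C)C)[C@@H](CCCO[Si](C)(C)C(C)(C)C)[C@]3(C)C=C[C@H]2C
A2 | alternative 2 | cis-fused decalenone | COc1cc(C)c(OCOC)c(C[C@]2(C)[C@@H]3CCC(C(C)(C)O[Si](CC)(CC)CC)=C[C@]3(C)CCC2=O)c1
A3 | alternative 3 | cis-fused bicyclic acetal enone | O1C[C@]2(C)[C@H](C[C@@H]1OCC)[C@@H](C)C(=O)C=C2C
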